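Lupulone's six-membered carbocycle alternates carbon-substituted ring atoms (C1 prenyl, C3 acyl, C5 diprenyl) with oxygenated ones (C2, C4, C6). The ring is therefore cut into three polarised two-carbon pieces: diprenylketene (C5=C6), a prenylated ethyl ynol ether (C1≡C2) and an acylated ethyl ynol ether (C3≡C4). One nickel-catalysed [2+2+2] cycloaddition should join them head to tail, making C2–C3, C4–C5 and C6–C1 and delivering the fully substituted cyclohexa-2,4-dienone with every side chain in place; quaternary C5 blocks aromatisation. The three partners are simple acyclic compounds, each one to four steps from commercial materials, and hydrolysis of the two enol ethers finishes the synthesis.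

Key step: step 8

Remark on the chemistry: the ring numbering above (C6 is the ketone carbon that comes from the ketene) is used throughout. The target has no stereocentre; the only one on the route (carbinol 14, racemic) is destroyed in step 7. Once both enol ethers are hydrolysed, C2, C4 and C6 are equivalent in role. The adduct from the opposite cyclic order of the three components would therefore give the same target, and only a head-to-head junction would be fatal. Ethyl is kept as the oxygen substituent because ethoxyacetylene is commercial. The ethoxyacetylide is used as its lithium salt for the alkylation (step 5), where a strongly nucleophilic acetylide in THF/DMPU is needed. It is used as its bromomagnesium salt for the carbonyl addition (step 6), where the less basic reagent limits enolisation of the aldehyde.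

Step 1
Reactants: 1 diethyl malonate; 2 prenyl bromide (1-bromo-3-methylbut-2-ene)
Product: 4 diethyl 2,2-bis(3-methylbut-2-en-1-yl)malonate, via diethyl 2-(3-methylbut-2-en-1-yl)malonate 3 (not isolated)
Conditions: NaH (2.4 equiv), THF, 0 °C; 2 (2.3 equiv), 0 → 50 °C
Reagents that add atoms: none
Why: Malonic ester dialkylation: the sodium enolate of the 1,3-diester is alkylated in SN2 fashion by the primary allylic bromide, and the excess NaH re-forms the enolate of mono-alkylated 3 so that the second prenyl group enters in the same flask.

Step 2
Reactants: 4 diethyl 2,2-bis(3-methylbut-2-en-1-yl)malonate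
Product: 5 ethyl 5-methyl-2-(3-methylbut-2-en-1-yl)hex-4-enoate (ethyl diprenylacetate)
Conditions: LiCl (2 equiv), H2O (2 equiv), DMSO, 170 °C
Reagents that add atoms: none
Why: Krapcho dealkoxycarbonylation: chloride dealkylates one ester of the geminal diester in hot wet DMSO and the resulting carboxylate loses CO2, a neutral process that leaves both trisubstituted alkenes untouched.

Step 3
Reactants: 5 ethyl 5-methyl-2-(3-methylbut-2-en-1-yl)hex-4-enoate
Product: 6 5-methyl-2-(3-methylbut-2-en-1-yl)hex-4-enoic acid (diprenylacetic acid)
Conditions: KOH, EtOH/H2O, reflux; then 1 M HCl, 0 °C (pH 3)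
Reagents that add atoms: potassium hydroxide, [K+].[OH-]
Why: Saponification of the α-branched ester with hydroxide followed by brief, cold acidification gives the acid without exposing the prenyl groups to conditions that would cause lactonisation.

Step 4
Reactants: 6 5-methyl-2-(3-methylbut-2-en-1-yl)hex-4-enoic acid
Product: 8 bis(3-methylbut-2-en-1-yl)ketene (diprenylketene), via 5-methyl-2-(3-methylbut-2-en-1-yl)hex-4-enoyl chloride 7 (not isolated)
Conditions: (COCl)2, DMF (cat.), CH2Cl2, 0 °C → rt; evaporate; Et3N (1.5 equiv), THF, rt → 50 °C, Ar; Schlenk filtration, bulb-to-bulb distillation, stored as a toluene solution at −30 °C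
Reagents that add atoms: none
Why: Acid chloride formation under DMF catalysis followed by amine-mediated dehydrochlorination (1,2-elimination via the acylammonium enolate) is the standard route to disubstituted ketenes, and a ketene with two primary alkyl substituents should persist long enough to be filtered from the ammonium salt and distilled, its alkenes being too close to the ketene carbon for an intramolecular [2+2] addition.

Step 5
Reactants: 9 ethoxyacetylene (ethoxyethyne, used as its commercial hexanes solution); 2 prenyl bromide
Product: 11 1-ethoxy-5-methylhex-4-en-1-yne, via lithium ethoxyacetylide 10 (not isolated)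
Conditions: n-BuLi (0.95 equiv), THF, −78 °C; DMPU, 2, −78 → 0 °C; chromatography on Et3N-deactivated silica
Reagents that add atoms: none
Why: SN2 alkylation of a lithium alkoxyacetylide with a reactive primary allylic bromide in the presence of a dipolar cosolvent is an established route to 1-alkoxyalk-1-ynes, attack at the unhindered primary carbon being preferred over the SN2′ mode.

Step 6
Reactants: 9 ethoxyacetylene; 12 3-methylbutanal
Product: 14 (±)-1-ethoxy-5-methylhex-1-yn-3-ol, via ethoxyethynylmagnesium bromide 13 (not isolated)
Conditions: EtMgBr (1.0 equiv), THF, 0 °C → rt; 12, −20 → 0 °C; sat. aq. NH4Cl, 0 °C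
Reagents that add atoms: none
Why: Alkynyl Grignard addition to an aldehyde: deprotonation of 9 by EtMgBr gives the bromomagnesium acetylide, which adds 1,2 to the aliphatic aldehyde (the classical entry to ethoxyethynyl carbinols) with little enolisation; the carbinol stereocentre forms without control as a racemate and is removed in the next step, and the near-neutral NH4Cl quench avoids Meyer–Schuster rearrangement.

Step 7
Reactants: 14 (±)-1-ethoxy-5-methylhex-1-yn-3-ol
Product: 15 1-ethoxy-5-methylhex-1-yn-3-one
Conditions: activated MnO2 (excess), CH2Cl2, rt; filtration through Celite
Reagents that add atoms: none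
Why: Activated MnO2 oxidises propargylic alcohols chemoselectively under neutral heterogeneous conditions, which suits the acid-sensitive ynol ether and delivers the push–pull alkynone.

Step 8
Reactants: 8 bis(3-methylbut-2-en-1-yl)ketene; 11 1-ethoxy-5-methylhex-4-en-1-yne; 15 1-ethoxy-5-methylhex-1-yn-3-one
Product: 16 3,5-diethoxy-4-(3-methylbutanoyl)-2,6,6-tris(3-methylbut-2-en-1-yl)cyclohexa-2,4-dien-1-one (lupulone diethyl ether; achiral)
Conditions: Ni(cod)2 (10 mol %), 1,4-bis(diphenylphosphino)butane (10 mol %, premixed), toluene, 0 °C → rt, Ar; 11 (1.5 equiv) charged with the catalyst, 15 (1.0 equiv) and 8 (1.3 equiv) added together by syringe pump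
Reagents that add atoms: none
Why: Proposed new method: zerovalent nickel bearing the chelating diphosphine is expected to couple the ketene C=C bond oxidatively with the electron-rich ynol ether 11, the nucleophilic prenyl-bearing carbon C1 bonding to the electrophilic ketene carbon C6 to give a five-membered nickelacycle that is a nickel enolate at C5 and an α-ethoxyvinyl nickel at C2. The electron-poor alkynone 15 then inserts into the enolate Ni–C5 bond in the conjugate sense (C5 to the ethoxy-bearing carbon C4), and C–C reductive elimination from the seven-membered nickelacycle joins C2 to C3 and returns zerovalent nickel; an alkyne-first sequence through a nickelacyclopentadiene would give the same three bonds. The closest known reaction type is the nickel/diphosphine-catalysed [2+2+2] cycloaddition of tethered diynes with disubstituted ketenes to cyclohexa-2,4-dienones, together with intermolecular nickel-catalysed co-cyclisations of two alkynes with CO2 or isocyanates; the untethered union of two different alkynes with a ketene is the unprecedented part. The six-membered carbocycle is closed by that final reductive elimination (a formal [2+2+2] cycloaddition), and no stereocentre is created because C5 carries two identical prenyl groups. The step needs cross- instead of homo-coupling of the alkynes, strictly alternating (head-to-tail) regiochemistry and suppression of the uncatalysed ketene–ynol ether [2+2] addition to a cyclobutenone: the donor/acceptor difference between 11 and 15, the polarisation of each triple bond by its ethoxy group (reinforced in 15 by the acyl group), the steric shielding of the diprenylketene and its slow addition at low temperature are the elements expected to secure them. Quaternary C5 prevents tautomerisation to a phenol, so the cross-conjugated dienone is the end point.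

Step 9
Reactants: 16 lupulone diethyl ether
Product: 17 lupulone (3,5-dihydroxy-4-(3-methylbutanoyl)-2,6,6-tris(3-methylbut-2-en-1-yl)cyclohexa-2,4-dien-1-one; achiral)
Conditions: LiOH, H2O/1,4-dioxane (degassed), 80 °C, Ar; then 1 M HCl, 0 °C (pH 3)
Reagents that add atoms: lithium hydroxide, [Li+].[OH-]
Why: Each ethoxy group sits on the β-carbon of an enone, so hydroxide cleaves both by conjugate addition–elimination (vinylogous ester hydrolysis, the usual unmasking of O-alkylated polyprenylated acylphloroglucinols), the product surviving as its delocalised enolate until cold acidification and the prenyl groups being inert to base.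

Compound list
1 | diethyl malonate | CCOC(=O)CC(=O)OCC | starting material
2 | prenyl bromide (1-bromo-3-methylbut-2-ene) | CC(C)=CCBr | starting material
3 | diethyl 2-(3-methylbut-2-en-1-yl)malonate | CCOC(=O)C(CC=C(C)C)C(=O)OCC | intermediate (not isolated)
4 | diethyl 2,2-bis(3-methylbut-2-en-1-yl)malonate | CCOC(=O)C(CC=C(C)C)(CC=C(C)C)C(=O)OCC | intermediate
5 | ethyl 5-methyl-2-(3-methylbut-2-en-1-yl)hex-4-enoate | CCOC(=O)C(CC=C(C)C)CC=C(C)C | intermediate
6 | 5-methyl-2-(3-methylbut-2-en-1-yl)hex-4-enoic acid | CC(C)=CCC(CC=C(C)C)C(=O)O | intermediate
7 | 5-methyl-2-(3-methylbut-2-en-1-yl)hex-4-enoyl chloride | CC(C)=CCC(CC=C(C)C)C(=O)Cl | intermediate (not isolated)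
8 | bis(3-methylbut-2-en-1-yl)ketene (diprenylketene) | CC(C)=CCC(=C=O)CC=C(C)C | intermediate
9 | ethoxyacetylene (ethoxyethyne) | C#COCC | starting material
10 | lithium ethoxyacetylide | [Li]C#COCC | intermediate (not isolated)
11 | 1-ethoxy-5-methylhex-4-en-1-yne | CCOC#CCC=C(C)C | intermediate
12 | 3-methylbutanal | CC(C)CC=O | starting material
13 | ethoxyethynylmagnesium bromide | CCOC#C[Mg]Br | intermediate (not isolated)
14 | (±)-1-ethoxy-5-methylhex-1-yn-3-ol (racemic) | CCOC#CC(O)CC(C)C | intermediate
15 | 1-ethoxy-5-methylhex-1-yn-3-one | CCOC#CC(=O)CC(C)C | intermediate
16 | 3,5-diethoxy-4-(3-methylbutanoyl)-2,6,6-tris(3-methylbut-2-en-1-yl)cyclohexa-2,4-dien-1-one (lupulone diethyl ether) | CCOC1=C(CC=C(C)C)C(=O)C(CC=C(C)C)(CC=C(C)C)C(OCC)=C1C(=O)CC(C)C | intermediate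
17 | lupulone | CC(C)=CCC1=C(O)C(C(=O)CC(C)C)=C(O)C(CC=C(C)C)(CC=C(C)C)C1=O | target

Total step count: 9 steps.
Longest linear sequence: 6 steps (steps 1, 2, 3, 4, 8, 9, from diethyl malonate).

Steps most likely to fail

Step 8 (Proposed new method). The alkynes may oligomerise among themselves at nickel, a head-to-head junction may form, the ketene may be decarbonylated at the metal, or the thermal ketene–ynol ether [2+2] addition may outrun catalysis. The fallback uses known chemistry and takes the ring from an arene. Phloroglucinol is C-acylated with 3-methylbutanoyl chloride (AlCl3, nitrobenzene/CH2Cl2, Friedel–Crafts acylation) to give phlorisovalerophenone, 3-methyl-1-(2,4,6-trihydroxyphenyl)butan-1-one F1. F1 is then C-prenylated three times with 2 (NaOMe, MeOH, 0 °C); the third alkylation is geminal and dearomatising, and under- and over-alkylated products would have to be separated. This fallback sets out from 2 and comes back to the route at 17.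

Step 4. Dehydrochlorination of the α-branched acid chloride may stall, the ketene may be acylated by unreacted acid chloride, or it may dimerise during distillation from the ammonium salt. The fallback makes the ketene by decarboxylative fragmentation of a malonic mixed anhydride. Diester 4 is saponified (KOH, aqueous EtOH, reflux; cold acidification) to 2,2-bis(3-methylbut-2-en-1-yl)malonic acid F2. Trifluoroacetic anhydride in ether at 0 °C, followed by pyridine to neutralise the acid, converts F2 into 2,2-bis(3-methylbut-2-en-1-yl)malonic bis(trifluoroacetic) anhydride F3. Gentle thermolysis of F3 under reduced pressure expels CO2 and trifluoroacetic anhydride and distils the ketene free of amine salts. This fallback sets out from 4 and comes back at 8.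

Step 7. The ethoxyethynyl carbinol may undergo Meyer–Schuster rearrangement on the oxidant surface, or the push–pull alkynone may be hydrated or oligomerise during long contact with the solid. The fallback brings in the ketone oxidation level by acylation. 3-Methylbutanoyl chloride and N,O-dimethylhydroxylamine hydrochloride (pyridine, CH2Cl2, 0 °C) give the Weinreb amide N-methoxy-N,3-dimethylbutanamide F4. F4 is added to lithium ethoxyacetylide 10 (generated from 9 as in step 5: n-BuLi, THF, −78 °C), and an inverse quench into cold aqueous NaH2PO4 protonates the liberated hydroxylamine before it can add to the alkynone. This fallback sets out from 9 and comes back at 15.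

Further compounds
F1 | step 8 | 3-methyl-1-(2,4,6-trihydroxyphenyl)butan-1-one (phlorisovalerophenone) | CC(C)CC(=O)c1c(O)cc(O)cc1O
F2 | step 4 | 2,2-bis(3-methylbut-2-en-1-yl)malonic acid | CC(C)=CCC(CC=C(C)C)(C(=O)O)C(=O)O
F3 | step 4 | 2,2-bis(3-methylbut-2-en-1-yl)malonic bis(trifluoroacetic) anhydride | CC(C)=CCC(CC=C(C)C)(C(=O)OC(=O)C(F)(F)F)C(=O)OC(=O)C(F)(F)F
F4 | step 7 | N-methoxy-N,3-dimethylbutanamide | CC(C)CC(=O)N(C)OC
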